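**Plan**

Locants: ring C1 (C(OH)CH3), C2 (quaternary), C3 (CH carrying the hydroxypropyl chain C1''–C3''), C4 (alkylidene carbon), C5, C6; side chain C1'–C12' outward from C2.
Cuts, in retrosynthetic order: the enal C4=C bond (back to a C4 ketone and an isopropenyl unit), the C2'–C3' sp3–sp2 bond, the ring bond C1–C2, the C2=C1' enoate (methyl and ester onto an alkyne), the aldol bond C3–C4, and C5'–C6' in the side chain.
Enabling feature: C1 and C2 are adjacent, fully substituted ring carbons that both trace back to electrophilic carbons (a methyl ketone carbonyl and the β-carbon of a C2=C1'–C2' enoate), so a ketyl made by electron transfer can join them.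
Forward: the C3'–C12' alkenyl iodide is made first; then the acyclic keto enoate is built, the only ring (the cyclohexane) is closed by the samarium step, the chain is attached by Negishi coupling, and the enal is installed last before desilylation.
Stereochemistry: C8' from the chiral pool, C5' from a ligand-controlled alkenylzinc addition, C3 and the temporary C4 carbinol from an oxazolidinone syn aldol, C1 and C2 from the chair of the ring closure; E alkenes from syn hydroboration and syn carboalumination, the Z enal from allylic strain.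

Key step: step 15

Remark on the chemistry: the target is read from its SMILES as (1S,2S,3R,5'S,8'S) with a (Z)-configured exocyclic enal and (3'E,6'E) alkenes; the ring locants above are used in the names of all ring compounds.

**Route**

Step 1
Reactants: 1 (S)-citronellal
Product: 3 (3S)-3,7-dimethyloct-6-en-1-yne, via alkenyl nonaflate 2 (not isolated)
Conditions: C4F9SO2F, phosphazene base P2-Et, DMF, −30 °C → rt
Reagents that add atoms: none
Why: Nonaflation of the aldehyde enolate followed by base-induced E2 loss of nonaflate (a non-homologating aldehyde-to-alkyne conversion) should give the alkyne with all ten carbons of 1, the C3 stereocentre lying off the enolisation path and a terminal alkyne not being isomerised to the allene by this base.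

Step 2
Reactants: 4 propargyl alcohol
Product: 6 (E)-3-iodo-2-methylprop-2-en-1-ol, via alkenylalane 5 (not isolated)
Conditions: Me3Al, Cp2ZrCl2 (cat.), CH2Cl2, 0 °C → rt; then I2, THF, −30 °C
Reagents that add atoms: trimethylaluminium (C[Al](C)C); iodine (II)
Why: Negishi carboalumination adds methyl and aluminium syn across the alkyne (methyl to the internal carbon), and iodinolysis with retention gives the (E)-iodide.

Step 3
Reactants: 6 (E)-3-iodo-2-methylprop-2-en-1-ol
Product: 7 (E)-3-iodo-2-methylprop-2-enal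
Conditions: MnO2 (activated), CH2Cl2, rt
Reagents that add atoms: none
Why: Allylic oxidation with MnO2 is selective for the allylic alcohol and leaves the alkenyl iodide and its geometry untouched.

Step 4
Reactants: 3 (3S)-3,7-dimethyloct-6-en-1-yne; 7 (E)-3-iodo-2-methylprop-2-enal
Product: 10 (1E,3S,4E,6S)-1-iodo-2,6,10-trimethylundeca-1,4,9-trien-3-ol, via alkenyldicyclohexylborane 8 (not isolated), via alkenylmethylzinc 9 (not isolated)
Conditions: Cy2BH, toluene, 0 °C → rt; Me2Zn, −78 °C; (−)-MIB (5 mol%); then 7, −20 °C → 0 °C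
Reagents that add atoms: none
Why: Syn hydroboration of the terminal alkyne gives the (E)-alkenylborane, boron-to-zinc exchange the alkenylzinc, and the (2S)-configured amino alcohol ligand (−)-MIB should direct alkenyl transfer to the Si face of the enal (catalytic asymmetric alkenylzinc addition), which corresponds to the 5'S carbinol while C8' is untouched.

Step 5
Reactants: 10 (1E,3S,4E,6S)-1-iodo-2,6,10-trimethylundeca-1,4,9-trien-3-ol
Product: 11 TBS ether of 10 (C3'–C12' alkenyl iodide)
Conditions: TBSCl, imidazole, DMF, rt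
Reagents that add atoms: tert-butyldimethylsilyl chloride (CC(C)(C)[Si](C)(C)Cl)
Why: Standard silylation of a secondary alcohol under basic conditions that cannot ionise the bis-allylic position.

Step 6
Reactants: 12 δ-valerolactone
Product: 15 5-[(tert-butyldiphenylsilyl)oxy]pentanoic acid, via sodium 5-hydroxypentanoate 13 (not isolated), via bis-silylated ester 14 (not isolated)
Conditions: NaOH, H2O/MeOH, rt, evaporate; TBDPSCl, imidazole, DMF, rt; K2CO3, MeOH/THF/H2O; aq. HCl to pH 4
Reagents that add atoms: sodium hydroxide ([Na+].[OH-]); tert-butyldiphenylsilyl chloride (CC(C)(C)[Si](Cl)(c1ccccc1)c1ccccc1)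
Why: Saponification opens the lactone, the silyl chloride caps both oxygens and carbonate cleaves only the labile silyl ester, a routine one-flask entry to ω-silyloxy acids.

Step 7
Reactants: 15 5-[(tert-butyldiphenylsilyl)oxy]pentanoic acid; 16 (R)-4-benzyl-2-oxazolidinone
Product: 18 (R)-4-benzyl-3-{5-[(tert-butyldiphenylsilyl)oxy]pentanoyl}oxazolidin-2-one, via mixed pivalic anhydride 17 (not isolated)
Conditions: PivCl, Et3N, THF, −20 °C; then LiCl, 16, −20 °C → rt
Reagents that add atoms: none
Why: N-Acylation of the oxazolidinone through the mixed pivalic anhydride with LiCl activation is the standard way to Evans imides.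

Step 8
Reactants: 18 (R)-4-benzyl-3-{5-[(tert-butyldiphenylsilyl)oxy]pentanoyl}oxazolidin-2-one; 19 pent-4-enal
Product: 22 syn aldol adduct (C3 R; C4 S), via Z-boron enolate 20 (not isolated), via boron aldolate 21 (not isolated)
Conditions: Bu2BOTf, i-Pr2NEt, CH2Cl2, 0 °C; 19, −78 °C → 0 °C; pH 7 buffer, MeOH, H2O2, 0 °C
Reagents that add atoms: none
Why: Evans syn aldol in which the (Z)-boron enolate reacts through a Zimmerman–Traxler chair on the enolate face opposite the benzyl group of the (R)-auxiliary, setting C3 and C4 as the syn pair with C3 (R) and C4 (S).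

Step 9
Reactants: 22 syn aldol adduct
Product: 23 C4 triethylsilyl ether of 22
Conditions: TESOTf, 2,6-lutidine, CH2Cl2, −78 °C → 0 °C
Reagents that add atoms: triethylsilyl triflate (CC[Si](CC)(CC)OS(=O)(=O)C(F)(F)F)
Why: Silyl triflate and lutidine silylate a β-hydroxy imide quickly at low temperature without retro-aldol cleavage.

Step 10
Reactants: 23 C4 triethylsilyl ether of 22
Product: 24 (2S,3S)-2-{3-[(tert-butyldiphenylsilyl)oxy]propyl}-3-[(triethylsilyl)oxy]hept-6-en-1-ol
Conditions: LiBH4, MeOH (1 equiv), THF, 0 °C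
Reagents that add atoms: none
Why: Reductive removal of the auxiliary with LiBH4 attacks the exocyclic imide carbonyl and spares silyl ethers and the alkene.

Step 11
Reactants: 24 primary alcohol
Product: 25 (2R,3S)-2-{3-[(tert-butyldiphenylsilyl)oxy]propyl}-3-[(triethylsilyl)oxy]hept-6-enal
Conditions: Dess–Martin periodinane, CH2Cl2, 0 °C → rt
Reagents that add atoms: none
Why: Dess–Martin oxidation gives the α-branched aldehyde under conditions mild enough not to epimerise C3.

Step 12
Reactants: 25 aldehyde
Product: 26 terminal alkyne (C2≡C1'H on C3)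
Conditions: dimethyl (1-diazo-2-oxopropyl)phosphonate, K2CO3, MeOH, 0 °C → rt
Reagents that add atoms: dimethyl (1-diazo-2-oxopropyl)phosphonate (CC(=O)C(=[N+]=[N-])P(=O)(OC)OC)
Why: Ohira–Bestmann homologation converts the aldehyde to the terminal alkyne in a weakly basic medium that normally preserves α-stereocentres and silyl ethers.

Step 13
Reactants: 26 terminal alkyne
Product: 28 methyl (2E,4S,5S)-4-{3-[(tert-butyldiphenylsilyl)oxy]propyl}-3-methyl-5-[(triethylsilyl)oxy]nona-2,8-dienoate, via alkenyldimethylalane 27 (not isolated)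
Conditions: Me3Al, Cp2ZrCl2 (cat.), CH2Cl2, 0 °C → rt; then ClCO2Me, 0 °C → rt
Reagents that add atoms: trimethylaluminium (C[Al](C)C); methyl chloroformate (COC(=O)Cl)
Why: Negishi carboalumination adds methyl to C2 and aluminium to C1' in syn fashion and acylation of the alkenylalane by the chloroformate with retention gives the (E)-enoate with C3 trans to the ester, the isolated terminal alkene being far less reactive than the alkyne toward methylalumination.

Step 14
Reactants: 28 dienoate
Product: 29 methyl (2E,4S,5S)-4-{3-[(tert-butyldiphenylsilyl)oxy]propyl}-3-methyl-8-oxo-5-[(triethylsilyl)oxy]non-2-enoate (acyclic keto enoate)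
Conditions: PdCl2 (10 mol%), Cu(OAc)2 (20 mol%), O2 (1 atm), DMA/H2O, rt
Reagents that add atoms: water (O)
Why: Tsuji–Wacker oxidation converts the monosubstituted alkene to the methyl ketone with Markovnikov selectivity, the conjugated trisubstituted enoate being inert and the acetate co-oxidant keeping the medium mild enough for the silyl ethers.

Step 15
Reactants: 29 acyclic keto enoate
Product: 30 cyclohexanol hydroxy ester (C1 tertiary alcohol; C2 quaternary carbon bearing CH2CO2Me)
Conditions: SmI2 (2.5 equiv), HMPA, t-BuOH, THF, −78 °C → 0 °C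
Reagents that add atoms: none
Why: Electron transfer from HMPA-ligated divalent samarium to the methyl ketone gives a samarium ketyl whose carbon adds to the β-carbon of the (E)-enoate, a second electron turns the α-ester radical into a samarium enolate and tert-butanol protonates it, which is the established SmI2 ketyl–olefin (ketone–enoate) reductive cyclisation. The cyclohexane ring closes 6-exo-trig by forming the C1–C2 bond between two carbons that were both electrophilic. C1 is set by the bulky samarium-bound oxygen taking the equatorial site of the chair (methyl axial) and C2 by the enoate arm C1'–C2' taking the equatorial site (methyl axial), so that the hydroxyl ends trans to the arm and cis to the C2 methyl; their sense relative to the rest of the ring is dictated by the C3 chain and the C4 triethylsilyloxy group, which sit trans-diequatorial as fixed by the syn aldol. The step needs ketyl formation ahead of enoate reduction, secured by the easier reduction of the unconjugated ketone under SmI2–HMPA, and diastereoselection, secured by the two equatorial anchors at C3 and C4 and by the (E)-enoate, whose vinylic hydrogen and not its ester faces C3. The trans-disposed hydroxy ester is not expected to lactonise under these cold, non-acidic conditions and is carried on as such.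

Step 16
Reactants: 30 cyclohexanol hydroxy ester
Product: 31 C1,C4-bis(triethylsilyl) ether ester
Conditions: TESOTf, 2,6-lutidine, CH2Cl2, 0 °C → rt
Reagents that add atoms: triethylsilyl triflate (CC[Si](CC)(CC)OS(=O)(=O)C(F)(F)F)
Why: The reactive silyl triflate caps the hindered tertiary alcohol so that it cannot quench the organozinc, cyclise onto C2' during iodination or intercept a C4 cation later.

Step 17
Reactants: 31 bis(triethylsilyl) ether ester
Product: 32 C2' primary alcohol
Conditions: i-Bu2AlH, CH2Cl2, −78 °C → 0 °C; aq. potassium sodium tartrate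
Reagents that add atoms: none
Why: i-Bu2AlH reduces the methyl ester to the primary alcohol and leaves the silyl ethers alone.

Step 18
Reactants: 32 C2' primary alcohol
Product: 33 C2' primary iodide
Conditions: I2, PPh3, imidazole, CH2Cl2, 0 °C → rt
Reagents that add atoms: iodine (II)
Why: Appel-type iodination converts the unhindered primary alcohol to the iodide by SN2 displacement of the alkoxyphosphonium group.

Step 19
Reactants: 33 C2' primary iodide; 11 C3'–C12' alkenyl iodide
Product: 35 coupled tetrasilyl ether (C2'–C3' bond formed), via alkylzinc iodide 34 (not isolated)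
Conditions: Zn dust (activated), LiCl, THF, 40 °C; then 11, PdCl2(dppf) (5 mol%), THF, rt → 50 °C
Reagents that add atoms: none
Why: Negishi coupling in which zinc inserts into the primary C–I bond and zerovalent palladium, formed from PdCl2(dppf), couples the alkylzinc with the alkenyl iodide with retention of the (E)-C3'=C4' geometry.

Step 20
Reactants: 35 coupled tetrasilyl ether
Product: 36 C4 secondary alcohol
Conditions: PPTS (cat.), MeOH/CH2Cl2, 0 °C
Reagents that add atoms: none
Why: Acid-catalysed methanolysis should remove the secondary triethylsilyl ether well before the tertiary triethylsilyl, the secondary TBS and the primary TBDPS ethers, following the usual steric grading of silyl ether lability.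

Step 21
Reactants: 36 C4 secondary alcohol
Product: 37 C4 ketone
Conditions: Dess–Martin periodinane, NaHCO3, CH2Cl2, 0 °C → rt
Reagents that add atoms: none
Why: Buffered Dess–Martin oxidation gives the ketone, and since the C3 chain already occupies its thermodynamically preferred equatorial position enolisation toward C3 is harmless.

Step 22
Reactants: 37 C4 ketone
Product: 38 C4 isopropenyl carbinol
Conditions: isopropenylmagnesium bromide, CeCl3 (anhydrous), THF, −78 °C → 0 °C
Reagents that add atoms: isopropenylmagnesium bromide (CC(=C)[Mg]Br)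
Why: The weakly basic organocerium reagent adds 1,2 to the hindered, enolisable ketone, expected from the equatorial direction because the axial C2 methyl blocks the axial path (4R), and the new C4 configuration is erased in the next step.

Step 23
Reactants: 38 C4 isopropenyl carbinol
Product: 39 trisilylated (Z)-enal
Conditions: pyridinium chlorochromate (C5H5NH[CrO3Cl]), 4 Å molecular sieves, CH2Cl2, rt
Reagents that add atoms: pyridinium chlorochromate ([O-][Cr](=O)(=O)Cl.c1cc[nH+]cc1)
Why: Babler–Dauben oxidative transposition in which the tertiary allylic chromate ester undergoes a [3,3]-sigmatropic shift to the primary allylic chromate and is oxidised to the enal, the methyl of the new tetrasubstituted alkene expected to settle on the C5 side and the smaller formyl group next to the substituted C3 (allylic 1,3-strain), which is the Z geometry.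

Step 24
Reactants: 39 trisilylated (Z)-enal
Product: 40 CNP0323596.2 (target)
Conditions: Bu4NF, AcOH (1:1), THF, rt → 40 °C
Reagents that add atoms: none
Why: Buffered fluoride cleaves the tertiary triethylsilyl, the secondary TBS and the primary TBDPS ethers by Si–F bond formation without exposing the enal to strong base or the bis-allylic alcohol to acid.

**Compound list**

1 | (S)-citronellal, (3S)-3,7-dimethyloct-6-enal | CC(C)=CCC[C@H](C)CC=O | starting material
2 | (3S)-3,7-dimethylocta-1,6-dien-1-yl nonafluorobutane-1-sulfonate (E/Z mixture, not isolated) | CC(C)=CCC[C@H](C)C=COS(=O)(=O)C(F)(F)C(F)(F)C(F)(F)C(F)(F)F | intermediate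
3 | (3S)-3,7-dimethyloct-6-en-1-yne | CC(C)=CCC[C@H](C)C#C | intermediate
4 | propargyl alcohol, prop-2-yn-1-ol | C#CCO | starting material
5 | dimethylaluminium (E)-3-(dimethylalumanyl)-2-methylprop-2-en-1-olate (not isolated) | C[Al](C)/C=C(\C)CO[Al](C)C | intermediate
6 | (E)-3-iodo-2-methylprop-2-en-1-ol | OC/C(C)=C/I | intermediate
7 | (E)-3-iodo-2-methylprop-2-enal | O=C/C(C)=C/I | intermediate
8 | dicyclohexyl[(1E,3S)-3,7-dimethylocta-1,6-dien-1-yl]borane (not isolated) | CC(C)=CCC[C@H](C)/C=C/B(C1CCCCC1)C1CCCCC1 | intermediate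
9 | [(1E,3S)-3,7-dimethylocta-1,6-dien-1-yl](methyl)zinc (not isolated) | CC(C)=CCC[C@H](C)/C=C/[Zn]C | intermediate
10 | (1E,3S,4E,6S)-1-iodo-2,6,10-trimethylundeca-1,4,9-trien-3-ol | CC(C)=CCC[C@H](C)/C=C/[C@H](O)/C(C)=C/I | intermediate
11 | tert-butyl{[(1E,3S,4E,6S)-1-iodo-2,6,10-trimethylundeca-1,4,9-trien-3-yl]oxy}dimethylsilane (C3'–C12' alkenyl iodide) | CC(C)=CCC[C@H](C)/C=C/[C@H](O[Si](C)(C)C(C)(C)C)/C(C)=C/I | intermediate
12 | δ-valerolactone | O=C1CCCCO1 | starting material
13 | sodium 5-hydroxypentanoate (not isolated) | [Na+].[O-]C(=O)CCCCO | intermediate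
14 | tert-butyldiphenylsilyl 5-[(tert-butyldiphenylsilyl)oxy]pentanoate (not isolated) | CC(C)(C)[Si](OCCCCC(=O)O[Si](c1ccccc1)(c1ccccc1)C(C)(C)C)(c1ccccc1)c1ccccc1 | intermediate
15 | 5-[(tert-butyldiphenylsilyl)oxy]pentanoic acid | CC(C)(C)[Si](OCCCCC(=O)O)(c1ccccc1)c1ccccc1 | intermediate
16 | (R)-4-benzyl-2-oxazolidinone | O=C1N[C@H](Cc2ccccc2)CO1 | starting material
17 | 5-[(tert-butyldiphenylsilyl)oxy]pentanoic pivalic anhydride (not isolated) | CC(C)(C)C(=O)OC(=O)CCCCO[Si](c1ccccc1)(c1ccccc1)C(C)(C)C | intermediate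
18 | (R)-4-benzyl-3-{5-[(tert-butyldiphenylsilyl)oxy]pentanoyl}oxazolidin-2-one | O=C1OC[C@@H](Cc2ccccc2)N1C(=O)CCCCO[Si](c1ccccc1)(c1ccccc1)C(C)(C)C | intermediate
19 | pent-4-enal | C=CCCC=O | starting material
20 | (Z)-dibutylboron enolate of 18 (not isolated) | CCCCB(CCCC)O/C(=C\CCCO[Si](c1ccccc1)(c1ccccc1)C(C)(C)C)N1[C@H](Cc2ccccc2)COC1=O | intermediate
21 | O-dibutylboryl aldolate of 22 (not isolated) | C=CCC[C@H](OB(CCCC)CCCC)[C@@H](CCCO[Si](c1ccccc1)(c1ccccc1)C(C)(C)C)C(=O)N1[C@H](Cc2ccccc2)COC1=O | intermediate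
22 | (R)-4-benzyl-3-[(2R,3S)-2-{3-[(tert-butyldiphenylsilyl)oxy]propyl}-3-hydroxyhept-6-enoyl]oxazolidin-2-one | C=CCC[C@H](O)[C@@H](CCCO[Si](c1ccccc1)(c1ccccc1)C(C)(C)C)C(=O)N1[C@H](Cc2ccccc2)COC1=O | intermediate
23 | (R)-4-benzyl-3-[(2R,3S)-2-{3-[(tert-butyldiphenylsilyl)oxy]propyl}-3-[(triethylsilyl)oxy]hept-6-enoyl]oxazolidin-2-one | C=CCC[C@H](O[Si](CC)(CC)CC)[C@@H](CCCO[Si](c1ccccc1)(c1ccccc1)C(C)(C)C)C(=O)N1[C@H](Cc2ccccc2)COC1=O | intermediate
24 | (2S,3S)-2-{3-[(tert-butyldiphenylsilyl)oxy]propyl}-3-[(triethylsilyl)oxy]hept-6-en-1-ol | C=CCC[C@H](O[Si](CC)(CC)CC)[C@@H](CCCO[Si](c1ccccc1)(c1ccccc1)C(C)(C)C)CO | intermediate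
25 | (2R,3S)-2-{3-[(tert-butyldiphenylsilyl)oxy]propyl}-3-[(triethylsilyl)oxy]hept-6-enal | C=CCC[C@H](O[Si](CC)(CC)CC)[C@@H](CCCO[Si](c1ccccc1)(c1ccccc1)C(C)(C)C)C=O | intermediate
26 | tert-butyl{[(4S,5S)-4-ethynyl-5-[(triethylsilyl)oxy]non-8-en-1-yl]oxy}diphenylsilane | C=CCC[C@H](O[Si](CC)(CC)CC)[C@@H](CCCO[Si](c1ccccc1)(c1ccccc1)C(C)(C)C)C#C | intermediate
27 | (E)-alkenyldimethylalane of 26, aluminium on C1' and methyl on C2 (not isolated) | C=CCC[C@H](O[Si](CC)(CC)CC)[C@@H](CCCO[Si](c1ccccc1)(c1ccccc1)C(C)(C)C)/C(C)=C/[Al](C)C | intermediate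
28 | methyl (2E,4S,5S)-4-{3-[(tert-butyldiphenylsilyl)oxy]propyl}-3-methyl-5-[(triethylsilyl)oxy]nona-2,8-dienoate | C=CCC[C@H](O[Si](CC)(CC)CC)[C@@H](CCCO[Si](c1ccccc1)(c1ccccc1)C(C)(C)C)/C(C)=C/C(=O)OC | intermediate
29 | methyl (2E,4S,5S)-4-{3-[(tert-butyldiphenylsilyl)oxy]propyl}-3-methyl-8-oxo-5-[(triethylsilyl)oxy]non-2-enoate (acyclic keto enoate) | COC(=O)/C=C(\C)[C@H](CCCO[Si](c1ccccc1)(c1ccccc1)C(C)(C)C)[C@@H](O[Si](CC)(CC)CC)CCC(C)=O | intermediate
30 | methyl [(1S,2S,3S,4S)-3-{3-[(tert-butyldiphenylsilyl)oxy]propyl}-1-hydroxy-1,2-dimethyl-4-[(triethylsilyl)oxy]cyclohex-2-yl]acetate (OH trans to the acetate arm, cis to the C2 methyl and the C3 chain) | COC(=O)C[C@@]1(C)[C@H](CCCO[Si](c2ccccc2)(c2ccccc2)C(C)(C)C)[C@@H](O[Si](CC)(CC)CC)CC[C@]1(C)O | intermediate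
31 | methyl [(1S,2S,3S,4S)-3-{3-[(tert-butyldiphenylsilyl)oxy]propyl}-1,2-dimethyl-1,4-bis[(triethylsilyl)oxy]cyclohex-2-yl]acetate | COC(=O)C[C@@]1(C)[C@H](CCCO[Si](c2ccccc2)(c2ccccc2)C(C)(C)C)[C@@H](O[Si](CC)(CC)CC)CC[C@]1(C)O[Si](CC)(CC)CC | intermediate
32 | 2-[(1S,2S,3S,4S)-3-{3-[(tert-butyldiphenylsilyl)oxy]propyl}-1,2-dimethyl-1,4-bis[(triethylsilyl)oxy]cyclohex-2-yl]ethan-1-ol | OCC[C@@]1(C)[C@H](CCCO[Si](c2ccccc2)(c2ccccc2)C(C)(C)C)[C@@H](O[Si](CC)(CC)CC)CC[C@]1(C)O[Si](CC)(CC)CC | intermediate
33 | C2' iodide: (1S,2S,3S,4S)-2-(2-iodoethyl)-3-{3-[(tert-butyldiphenylsilyl)oxy]propyl}-1,2-dimethyl-1,4-bis[(triethylsilyl)oxy]cyclohexane | ICC[C@@]1(C)[C@H](CCCO[Si](c2ccccc2)(c2ccccc2)C(C)(C)C)[C@@H](O[Si](CC)(CC)CC)CC[C@]1(C)O[Si](CC)(CC)CC | intermediate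
34 | alkylzinc iodide from 33, zinc on C2' (not isolated) | I[Zn]CC[C@@]1(C)[C@H](CCCO[Si](c2ccccc2)(c2ccccc2)C(C)(C)C)[C@@H](O[Si](CC)(CC)CC)CC[C@]1(C)O[Si](CC)(CC)CC | intermediate
35 | coupled tetrasilyl ether: ring (1S,2S,3S,4S) with C1 and C4 OTES, C3'' OTBDPS, side chain (3'E,5'S,6'E,8'S) with C5' OTBS | CC(C)=CCC[C@H](C)/C=C/[C@H](O[Si](C)(C)C(C)(C)C)/C(C)=C/CC[C@@]1(C)[C@H](CCCO[Si](c2ccccc2)(c2ccccc2)C(C)(C)C)[C@@H](O[Si](CC)(CC)CC)CC[C@]1(C)O[Si](CC)(CC)CC | intermediate
36 | C4 alcohol: as 35 with free C4 hydroxyl (4S) | CC(C)=CCC[C@H](C)/C=C/[C@H](O[Si](C)(C)C(C)(C)C)/C(C)=C/CC[C@@]1(C)[C@H](CCCO[Si](c2ccccc2)(c2ccccc2)C(C)(C)C)[C@@H](O)CC[C@]1(C)O[Si](CC)(CC)CC | intermediate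
37 | C4 ketone: ring (1S,2S,3S), C1 OTES, C3'' OTBDPS, C5' OTBS | CC(C)=CCC[C@H](C)/C=C/[C@H](O[Si](C)(C)C(C)(C)C)/C(C)=C/CC[C@@]1(C)[C@H](CCCO[Si](c2ccccc2)(c2ccccc2)C(C)(C)C)C(=O)CC[C@]1(C)O[Si](CC)(CC)CC | intermediate
38 | C4 isopropenyl carbinol: ring (1S,2S,3S,4R), isopropenyl equatorial and cis to the C2 side chain, hydroxyl axial | CC(C)=CCC[C@H](C)/C=C/[C@H](O[Si](C)(C)C(C)(C)C)/C(C)=C/CC[C@@]1(C)[C@H](CCCO[Si](c2ccccc2)(c2ccccc2)C(C)(C)C)[C@@](O)(C(C)=C)CC[C@]1(C)O[Si](CC)(CC)CC | intermediate
39 | trisilylated enal: target with C1 OTES, C3'' OTBDPS and C5' OTBS, exocyclic alkene Z (formyl cis to C3) | CC(C)=CCC[C@H](C)/C=C/[C@H](O[Si](C)(C)C(C)(C)C)/C(C)=C/CC[C@@]1(C)[C@H](CCCO[Si](c2ccccc2)(c2ccccc2)C(C)(C)C)/C(=C(/C)C=O)CC[C@]1(C)O[Si](CC)(CC)CC | intermediate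
40 | CNP0323596.2, (2Z)-2-[(2R,3S,4S)-4-hydroxy-2-(3-hydroxypropyl)-3,4-dimethyl-3-[(3E,5S,6E,8S)-5-hydroxy-4,8,12-trimethyltrideca-3,6,11-trien-1-yl]cyclohexylidene]propanal | CC(C)=CCC[C@H](C)/C=C/[C@H](O)/C(C)=C/CC[C@@]1(C)[C@H](CCCO)/C(=C(/C)C=O)CC[C@]1(C)O | target

**Count and risks**

Total step count: 24. Longest linear sequence: 19 steps (steps 6–24, from δ-valerolactone); the alkenyl iodide 11 takes 5 steps (steps 1–5) and enters at step 19.

Steps most likely to fail:

1. Step 15 (ring closure). Electron transfer may end in simple reduction of the ketone to a secondary alcohol, or of the enoate, before the hindered C1–C2 bond forms at the β,β-disubstituted acceptor, and the chair preference may be too weak to give one C1/C2 diastereomer. Fallback: a tin-mediated radical chain instead of two single-electron transfers. Setting out from 29, Bu3SnH (slow addition) and AIBN in benzene at 80 °C would add the tin radical reversibly to the ketone oxygen; the neutral O-stannyl ketyl, free of the large solvated metal, should cyclise 6-exo onto the enoate, and the α-ester radical would take hydrogen from the stannane. This gives the O-tributylstannyl ether of the cyclohexanol F1, whose Sn–O bond is hydrolysed on silica gel work-up, coming back to the route at 30.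

2. Step 23 (oxidative transposition). The [3,3] shift may deliver the tetrasubstituted alkene with poor geometric control, or the tertiary allylic chromate may ionise, leading to dehydration to a diene and to acid-induced loss of the bis-allylic silyl ether. Fallback: carbonyl olefination in place of addition and transposition. Setting out from ketone 37, a Horner–Wadsworth–Emmons reaction with diethyl (1-cyanoethyl)phosphonate (NaH, THF, 0 → 60 °C) would give the tetrasubstituted unsaturated nitrile F2 (Z isomer, separated from E). Reduction with i-Bu2AlH (toluene, −78 °C) and mild hydrolysis of the aldimine would come back to the route at 39, bypassing steps 22 and 23.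

3. Step 13 (carboalumination and acylation). Methylalumination may stall at the α-branched alkyne next to the silyloxy group, the pendant terminal alkene may be carbometalated in competition, or the alkenylalane may resist acylation. Fallback: build the enoate by olefination of a methyl ketone. Setting out from aldehyde 25, MeMgBr (Et2O, −78 °C) would give the secondary alcohol F3 (mixture of carbinol epimers), and Dess–Martin oxidation the methyl ketone F4. A Horner–Wadsworth–Emmons reaction with trimethyl phosphonoacetate (NaH, THF, 0 °C → rt) should favour the E isomer because the branched C3 is the larger ketone substituent, and comes back to the route at 28, bypassing steps 12 and 13.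

**Further compounds**

F1 | step 15 | O-tributylstannyl ether of 30 | COC(=O)C[C@@]1(C)[C@H](CCCO[Si](c2ccccc2)(c2ccccc2)C(C)(C)C)[C@@H](O[Si](CC)(CC)CC)CC[C@]1(C)O[Sn](CCCC)(CCCC)CCCC
F2 | step 23 | (Z)-unsaturated nitrile, 39 with C≡N in place of CHO | CC(C)=CCC[C@H](C)/C=C/[C@H](O[Si](C)(C)C(C)(C)C)/C(C)=C/CC[C@@]1(C)[C@H](CCCO[Si](c2ccccc2)(c2ccccc2)C(C)(C)C)/C(=C(/C)C#N)CC[C@]1(C)O[Si](CC)(CC)CC
F3 | step 13 | (3S,4S)-3-{3-[(tert-butyldiphenylsilyl)oxy]propyl}-4-[(triethylsilyl)oxy]oct-7-en-2-ol (carbinol epimers) | C=CCC[C@H](O[Si](CC)(CC)CC)[C@@H](CCCO[Si](c1ccccc1)(c1ccccc1)C(C)(C)C)C(C)O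
F4 | step 13 | (3R,4S)-3-{3-[(tert-butyldiphenylsilyl)oxy]propyl}-4-[(triethylsilyl)oxy]oct-7-en-2-one | C=CCC[C@H](O[Si](CC)(CC)CC)[C@@H](CCCO[Si](c1ccccc1)(c1ccccc1)C(C)(C)C)C(C)=O
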